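**Retrosynthetic overview**

1. Last step: acid cleavage of three MOM acetals from a fully assembled tris-MOM chalcone.
2. Chalcone C(aryl)–C(=O) bond: a C-4 aryllithium, made by directed ortho-metalation of the unprotected side-chain carbinol as its dianion, acylated by a cinnamoyl Weinreb amide (HWE from 4-hydroxybenzaldehyde). No Claisen–Schmidt aldol.
3. Key step: the side-chain C2–C3 bond and the (R)-carbinol are made together by a catalytic asymmetric Ni/Cr (Nozaki–Hiyama–Kishi) coupling of a 2,6-bis(MOM-oxy)phenylacetaldehyde with the enol triflate of 6-methylhept-5-en-2-one. No geranylation followed by epoxidation or ene oxidation.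
4. Arylacetaldehyde: resorcinol → bis-MOM ether → C-2 lithiation/allylation → Lemieux–Johnson cleavage.
5. No ring is formed; both benzene rings are bought (resorcinol, 4-hydroxybenzaldehyde).

**Assumption:** the (S)-configured Kishi oxazoline–sulfonamide ligand is taken to give the (R)-carbinol. I could not fix this sense from a model, so it must be checked on the first batch by Mosher ester analysis; the (R)-ligand is used with no other change if the sense is opposite. The ligand is a catalyst and is not counted as a step.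

**Route**

Step 1
Reactants: 1 resorcinol
Product: 3 1,3-bis(methoxymethoxy)benzene, via 3-(methoxymethoxy)phenol 2 (not isolated)
Conditions: MOMCl (2.5 equiv), i-Pr2NEt (3 equiv), CH2Cl2, 0 °C → rt
Reagents that add atoms: chloromethyl methyl ether (MOMCl), COCCl
Why: Base-mediated phenol O-alkylation with the α-chloro ether (MOM protection) runs stepwise through the mono-ether and installs the two ortho-directing groups used in steps 2 and 8.

Step 2
Reactants: 3 1,3-bis(methoxymethoxy)benzene; 4 allyl bromide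
Product: 6 2-allyl-1,3-bis(methoxymethoxy)benzene, via 2-lithio-1,3-bis(methoxymethoxy)benzene 5 (not isolated)
Conditions: n-BuLi (1.1 equiv), THF, 0 °C → rt, 1 h; CuI (10 mol %), 4, −40 °C → rt
Reagents that add atoms: n-butyllithium, [Li]CCCC (supplies only the Li of 5)
Why: Directed ortho-metalation removes the C2–H flanked by both OMOM groups, and the aryllithium is allylated by copper-catalysed substitution, for which SN2 and SN2′ give the same product.

Step 3
Reactants: 6 2-allyl-1,3-bis(methoxymethoxy)benzene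
Product: 8 2-[2,6-bis(methoxymethoxy)phenyl]acetaldehyde, via 3-[2,6-bis(methoxymethoxy)phenyl]propane-1,2-diol 7 (not isolated)
Conditions: OsO4 (2 mol %), NaIO4 (4 equiv), 2,6-lutidine (2 equiv), dioxane/H2O 3:1, rt; short silica plug, used at once
Reagents that add atoms: osmium tetroxide, O=[Os](=O)(=O)=O (catalytic carrier of both O atoms of 7); sodium periodate, [Na+].[O-]I(=O)(=O)=O (stoichiometric oxygen source that regenerates OsO4)
Why: Lemieux–Johnson oxidation (catalytic dihydroxylation of the only alkene, then periodate glycol cleavage) gives the arylacetaldehyde, and the lutidine-buffered medium spares the MOM acetals.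

Step 4
Reactants: 9 6-methylhept-5-en-2-one
Product: 11 6-methylhepta-1,5-dien-2-yl trifluoromethanesulfonate, via lithium 6-methylhepta-1,5-dien-2-olate 10 (not isolated)
Conditions: LDA (1.05 equiv), THF, −78 °C, 45 min; PhNTf2 (1.05 equiv), −78 → 0 °C; Et3N-deactivated silica
Reagents that add atoms: lithium diisopropylamide, [Li]N(C(C)C)C(C)C (supplies only the Li of 10); N-phenylbis(trifluoromethanesulfonimide), O=S(=O)(N(c1ccccc1)S(=O)(=O)C(F)(F)F)C(F)(F)F
Why: Kinetic deprotonation of the methyl ketone at CH3 followed by O-sulfonylation of the enolate (enol triflate formation) gives the 1-alken-2-yl triflate, and the remote trisubstituted alkene is inert.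

Step 5
Reactants: 8 2-[2,6-bis(methoxymethoxy)phenyl]acetaldehyde; 11 6-methylhepta-1,5-dien-2-yl trifluoromethanesulfonate
Product: 13 (2R)-1-[2,6-bis(methoxymethoxy)phenyl]-7-methyl-3-methylideneoct-6-en-2-ol, via zirconocene alkoxide 12 (not isolated)
Conditions: CrCl2 (10 mol %), (S)-N-[2-(4-isopropyl-4,5-dihydrooxazol-2-yl)-6-methylphenyl]methanesulfonamide (11 mol %), proton sponge (11 mol %), NiCl2·(2,9-dimethyl-1,10-phenanthroline) (2 mol %), Mn (2 equiv), Cp2ZrCl2 (1.2 equiv), LiCl (2 equiv), 11 (1.5 equiv), MeCN, rt; aqueous work-up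
Reagents that add atoms: zirconocene dichloride, Cl[Zr](Cl)(C1C=CC=C1)C1C=CC=C1 (supplies only the Cp2ZrCl of 12)
Why: In this catalytic asymmetric Nozaki–Hiyama–Kishi coupling, Ni(0) inserts into the C–OTf bond, the alkenyl group passes to the sulfonamide-ligated Cr(III), and the non-basic alkenylchromium adds to one enantioface of the enolisable aldehyde, so the ligand sets the new C2 stereocentre as R while Cp2ZrCl2 frees the alkoxide from Cr and Mn returns Cr(III) to Cr(II).

Step 6
Reactants: 14 4-hydroxybenzaldehyde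
Product: 15 4-(methoxymethoxy)benzaldehyde
Conditions: MOMCl (1.3 equiv), i-Pr2NEt (1.5 equiv), CH2Cl2, 0 °C → rt
Reagents that add atoms: chloromethyl methyl ether (MOMCl), COCCl
Why: Phenol O-alkylation (MOM protection) masks the acidic OH so that the later aryllithium is not quenched.

Step 7
Reactants: 15 4-(methoxymethoxy)benzaldehyde; 16 diethyl {2-[methoxy(methyl)amino]-2-oxoethyl}phosphonate
Product: 18 (2E)-N-methoxy-3-[4-(methoxymethoxy)phenyl]-N-methylprop-2-enamide, via sodium phosphonate carbanion 17 (not isolated)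
Conditions: NaH (1.1 equiv), THF, 0 °C; 15, 0 °C → rt
Reagents that add atoms: sodium hydride, [Na+].[H-] (supplies only the Na of 17)
Why: Horner–Wadsworth–Emmons olefination of the aryl aldehyde with the stabilised phosphonate anion gives the E-enamide (typically >20:1) because the addition is reversible and the anti-oxaphosphetane pathway wins.

Step 8
Reactants: 13 (2R)-1-[2,6-bis(methoxymethoxy)phenyl]-7-methyl-3-methylideneoct-6-en-2-ol; 18 (2E)-N-methoxy-3-[4-(methoxymethoxy)phenyl]-N-methylprop-2-enamide
Product: 21 (2E)-1-{3-[(2R)-2-hydroxy-7-methyl-3-methylideneoct-6-en-1-yl]-2,4-bis(methoxymethoxy)phenyl}-3-[4-(methoxymethoxy)phenyl]prop-2-en-1-one, via dilithiated carbinol 19 (not isolated), via tetrahedral lithium adduct 20 (not isolated)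
Conditions: n-BuLi (2.2 equiv), TMEDA (2.2 equiv), THF, −20 → 0 °C, 1.5 h; 18 (1.3 equiv), −78 → −10 °C; sat. aq NH4Cl
Reagents that add atoms: n-butyllithium, [Li]CCCC (supplies only the Li of 19 and 20)
Why: The first equivalent of base forms the lithium alkoxide, the second performs directed ortho-metalation at the only ring C–H next to an OMOM group, and the aryllithium adds 1,2 to the Weinreb amide (nucleophilic acyl substitution via a chelated tetrahedral adduct that gives the E-enone only on quench), leaving the carbinol stereocentre untouched.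

Step 9
Reactants: 21 (2E)-1-{3-[(2R)-2-hydroxy-7-methyl-3-methylideneoct-6-en-1-yl]-2,4-bis(methoxymethoxy)phenyl}-3-[4-(methoxymethoxy)phenyl]prop-2-en-1-one
Product: 22 (2E)-1-{2,4-dihydroxy-3-[(2R)-2-hydroxy-7-methyl-3-methylideneoct-6-en-1-yl]phenyl}-3-(4-hydroxyphenyl)prop-2-en-1-one
Conditions: 1.25 M HCl in MeOH, THF co-solvent, rt, followed by TLC; NaHCO3 quench
Reagents that add atoms: none
Why: Acid-catalysed transacetalisation (MOM methanolysis) frees the three phenols under conditions intended to be too mild to ionise the secondary allylic alcohol, protonate the alkenes or close the 2′-hydroxychalcone to a flavanone, so C2 stays R and the enone stays E.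

**Compound list**

1 | resorcinol (benzene-1,3-diol) | Oc1cccc(O)c1 | starting material
2 | 3-(methoxymethoxy)phenol | COCOc1cccc(O)c1 | intermediate (not isolated)
3 | 1,3-bis(methoxymethoxy)benzene | COCOc1cccc(OCOC)c1 | intermediate
4 | allyl bromide (3-bromoprop-1-ene) | C=CCBr | starting material
5 | 2-lithio-1,3-bis(methoxymethoxy)benzene | [Li]c1c(OCOC)cccc1OCOC | intermediate (not isolated)
6 | 2-allyl-1,3-bis(methoxymethoxy)benzene | C=CCc1c(OCOC)cccc1OCOC | intermediate
7 | 3-[2,6-bis(methoxymethoxy)phenyl]propane-1,2-diol (racemic) | OCC(O)Cc1c(OCOC)cccc1OCOC | intermediate (not isolated)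
8 | 2-[2,6-bis(methoxymethoxy)phenyl]acetaldehyde | O=CCc1c(OCOC)cccc1OCOC | intermediate
9 | 6-methylhept-5-en-2-one | CC(=O)CCC=C(C)C | starting material
10 | lithium 6-methylhepta-1,5-dien-2-olate | C=C(O[Li])CCC=C(C)C | intermediate (not isolated)
11 | 6-methylhepta-1,5-dien-2-yl trifluoromethanesulfonate | C=C(CCC=C(C)C)OS(=O)(=O)C(F)(F)F | intermediate
12 | chlorobis(cyclopentadienyl)zirconium (2R)-1-[2,6-bis(methoxymethoxy)phenyl]-7-methyl-3-methylideneoct-6-en-2-olate | C=C(CCC=C(C)C)[C@H](O[Zr](Cl)(C1C=CC=C1)C1C=CC=C1)Cc1c(OCOC)cccc1OCOC | intermediate (not isolated)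
13 | (2R)-1-[2,6-bis(methoxymethoxy)phenyl]-7-methyl-3-methylideneoct-6-en-2-ol | C=C(CCC=C(C)C)[C@H](O)Cc1c(OCOC)cccc1OCOC | intermediate
14 | 4-hydroxybenzaldehyde | O=Cc1ccc(O)cc1 | starting material
15 | 4-(methoxymethoxy)benzaldehyde | COCOc1ccc(C=O)cc1 | intermediate
16 | diethyl {2-[methoxy(methyl)amino]-2-oxoethyl}phosphonate | CCOP(=O)(CC(=O)N(C)OC)OCC | starting material
17 | sodium salt of the carbanion of 16 (α to P and C=O) | CCOP(=O)(OCC)[CH-]C(=O)N(C)OC.[Na+] | intermediate (not isolated)
18 | (2E)-N-methoxy-3-[4-(methoxymethoxy)phenyl]-N-methylprop-2-enamide | COCOc1ccc(/C=C/C(=O)N(C)OC)cc1 | intermediate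
19 | lithium (2R)-1-[3-lithio-2,6-bis(methoxymethoxy)phenyl]-7-methyl-3-methylideneoct-6-en-2-olate | C=C(CCC=C(C)C)[C@H](O[Li])Cc1c(OCOC)ccc([Li])c1OCOC | intermediate (not isolated)
20 | dilithium salt of the tetrahedral adduct of 19 and 18: aryl C(OLi)(N(OMe)Me)–CH=CH–aryl, E-alkene, side-chain OLi, both epimers at the new carbon | C=C(CCC=C(C)C)[C@H](O[Li])Cc1c(OCOC)ccc(C(O[Li])(N(C)OC)/C=C/c2ccc(OCOC)cc2)c1OCOC | intermediate (not isolated)
21 | (2E)-1-{3-[(2R)-2-hydroxy-7-methyl-3-methylideneoct-6-en-1-yl]-2,4-bis(methoxymethoxy)phenyl}-3-[4-(methoxymethoxy)phenyl]prop-2-en-1-one | C=C(CCC=C(C)C)[C@H](O)Cc1c(OCOC)ccc(C(=O)/C=C/c2ccc(OCOC)cc2)c1OCOC | intermediate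
22 | (2E)-1-{2,4-dihydroxy-3-[(2R)-2-hydroxy-7-methyl-3-methylideneoct-6-en-1-yl]phenyl}-3-(4-hydroxyphenyl)prop-2-en-1-one (CNP0307786.1) | C=C(CCC=C(C)C)[C@H](O)Cc1c(O)ccc(C(=O)/C=C/c2ccc(O)cc2)c1O | target

**Step count and risks**

Total step count: 9. Longest linear sequence: 6 steps (1 → 3 → 6 → 8 → 13 → 21 → 22). The side branches are 1 step (to 11) and 2 steps (to 18).

The three steps most likely to fail:

Step 5 (asymmetric Ni/Cr coupling). The risk is insufficient ee, or the wrong sense of induction, with an α-unbranched aldehyde flanked by two coordinating OMOM groups. The coupling itself should be reliable because alkenylchromium reagents do not enolise aldehydes. The fallback sets out from 13 of unsatisfactory enantiopurity and moves the stereochemistry-setting event from C–C bond formation to a ketone reduction. Dess–Martin periodinane (NaHCO3, CH2Cl2, 0 °C) gives 1-[2,6-bis(methoxymethoxy)phenyl]-7-methyl-3-methylideneoct-6-en-2-one F1. Reduction with (S)-Me-CBS oxazaborolidine (20 mol %) and catecholborane in toluene at −78 °C treats the α-branched alkenyl group as the large substituent. It delivers the catecholborate ester of the (R)-carbinol F2, which is hydrolysed on work-up, and the route is rejoined at 13.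

Step 8 (dianion ortho-metalation and acylation). The risk is incomplete or unselective lithiation of the aggregated alkoxide, and loss of 18 to surplus n-BuLi. The fallback sets out from 13 and gives up the protecting-group-free dianion. TBSOTf and 2,6-lutidine (CH2Cl2, −78 → 0 °C) give tert-butyl({(2R)-1-[2,6-bis(methoxymethoxy)phenyl]-7-methyl-3-methylideneoct-6-en-2-yl}oxy)dimethylsilane F3. Exactly one equivalent of s-BuLi/TMEDA (THF, −78 °C) gives its 3-lithio derivative F4. Addition of 18 gives the tetrahedral lithium adduct F5, and quench gives the silyl-protected chalcone (2E)-1-{3-[(2R)-2-(tert-butyldimethylsilyloxy)-7-methyl-3-methylideneoct-6-en-1-yl]-2,4-bis(methoxymethoxy)phenyl}-3-[4-(methoxymethoxy)phenyl]prop-2-en-1-one F6. The HCl/MeOH conditions of step 9 then remove the silyl ether together with the three MOM groups, so the fallback comes back to the route at 22.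

Step 9 (global MOM removal). The risk is acid-promoted closure of a flanking phenol onto the protonated 1,1-disubstituted alkene (hydroxychroman), or chalcone-to-flavanone isomerisation. The fallback sets out from 21 and replaces Brønsted-acid solvolysis by silyl transfer. TMSOTf and 2,2′-bipyridyl (CH2Cl2, 0 °C → rt) convert the three aryl MOM ethers into aryl silyl ethers and silylate the carbinol. This gives (2E)-1-{3-[(2R)-7-methyl-3-methylidene-2-(trimethylsilyloxy)oct-6-en-1-yl]-2,4-bis(trimethylsilyloxy)phenyl}-3-[4-(trimethylsilyloxy)phenyl]prop-2-en-1-one F7. Wet methanol with citric acid at rt desilylates it, and the fallback comes back to the route at 22.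

**Further compounds**

F1 | step 5 | 1-[2,6-bis(methoxymethoxy)phenyl]-7-methyl-3-methylideneoct-6-en-2-one | C=C(CCC=C(C)C)C(=O)Cc1c(OCOC)cccc1OCOC
F2 | step 5 | 2-({(2R)-1-[2,6-bis(methoxymethoxy)phenyl]-7-methyl-3-methylideneoct-6-en-2-yl}oxy)-1,3,2-benzodioxaborole | C=C(CCC=C(C)C)[C@H](OB1Oc2ccccc2O1)Cc1c(OCOC)cccc1OCOC
F3 | step 8 | tert-butyl({(2R)-1-[2,6-bis(methoxymethoxy)phenyl]-7-methyl-3-methylideneoct-6-en-2-yl}oxy)dimethylsilane | C=C(CCC=C(C)C)[C@H](O[Si](C)(C)C(C)(C)C)Cc1c(OCOC)cccc1OCOC
F4 | step 8 | tert-butyl({(2R)-1-[3-lithio-2,6-bis(methoxymethoxy)phenyl]-7-methyl-3-methylideneoct-6-en-2-yl}oxy)dimethylsilane | C=C(CCC=C(C)C)[C@H](O[Si](C)(C)C(C)(C)C)Cc1c(OCOC)ccc([Li])c1OCOC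
F5 | step 8 | lithium salt of the tetrahedral adduct of F4 and 18 (aryl C(OLi)(N(OMe)Me)–CH=CH–aryl, E-alkene, both epimers at the new carbon) | C=C(CCC=C(C)C)[C@H](O[Si](C)(C)C(C)(C)C)Cc1c(OCOC)ccc(C(O[Li])(N(C)OC)/C=C/c2ccc(OCOC)cc2)c1OCOC
F6 | step 8 | (2E)-1-{3-[(2R)-2-(tert-butyldimethylsilyloxy)-7-methyl-3-methylideneoct-6-en-1-yl]-2,4-bis(methoxymethoxy)phenyl}-3-[4-(methoxymethoxy)phenyl]prop-2-en-1-one | C=C(CCC=C(C)C)[C@H](O[Si](C)(C)C(C)(C)C)Cc1c(OCOC)ccc(C(=O)/C=C/c2ccc(OCOC)cc2)c1OCOC
F7 | step 9 | (2E)-1-{3-[(2R)-7-methyl-3-methylidene-2-(trimethylsilyloxy)oct-6-en-1-yl]-2,4-bis(trimethylsilyloxy)phenyl}-3-[4-(trimethylsilyloxy)phenyl]prop-2-en-1-one | C=C(CCC=C(C)C)[C@H](O[Si](C)(C)C)Cc1c(O[Si](C)(C)C)ccc(C(=O)/C=C/c2ccc(O[Si](C)(C)C)cc2)c1O[Si](C)(C)C
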